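Start from the small charge: read the 1.20 equiv of solid reagent and the 5.8 mol% of catalyst on the left-handed substrate alone, so that the solid reagent can serve 60.0 % of the two substrates charged together.

| setting | red | violet |
|---|---|---|
| left-handed substrate | 20 mM | 20 mM |
| solid reagent | 1.20 equiv | 1.20 equiv |
| catalyst | 5.8 mol% | 5.8 mol% |
| right-handed substrate | 20 mM | 20 mM |
| temperature | 90 °C | 70 °C |
| time | 25 s | 25 s |

1. the best flask by amount of left-handed product, in percent of the left-handed substrate and right-handed substrate together charged; "all alike" if 1.5 percentage points covers them all (red / violet / all alike)
2. amount of left-handed product at the end, in percent of the left-handed substrate and right-handed substrate together charged, red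
3. amount of left-handed product at the end, in percent of the left-handed substrate and right-handed substrate together charged, violet

- catalyst is single-handed; left-handed substrate and right-handed substrate are mirror images of each other, charged as a racemate, each of them at the stated concentration
- solid, in amounts per volume of the solution: solid reagent
- all constants are for 70 °C and move with temperature by the activation energies
- at the start none of the solid reagent is in solution

    coupling partner + catalyst + left-handed substrate → catalyst + left-handed product (k1 = 7330 M⁻² s⁻¹, Ea1 = 27.0 kJ mol⁻¹)
    coupling partner + catalyst + right-handed substrate → catalyst + right-handed product (k2 = 3580 M⁻² s⁻¹, Ea2 = 32.0 kJ mol⁻¹)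
    solid reagent ⇌ coupling partner, rate k3*(cs3 - [coupling partner]) while solid is left; crystals form when [coupling partner] > cs3 (cs3 = 4.6 mM, k3 = 3.18 s⁻¹)
    coupling partner → decomposed reagent (k4 = 0.0260 s⁻¹, Ea4 = 105 kJ mol⁻¹)
    (constants at 70 °C)

Define the left exposure E as the left-handed rate constant times the catalyst concentration times the time integral of dissolved coupling partner, so that a fraction exp(−E) of the left-handed substrate stands and exp(−E/s) of the right-handed, with s the selectivity factor, 1.86 in red and 2.05 in violet. Treat the solid reagent as a budget in fractions of the left-handed charge: its 1.20 equiv pays for left-handed substrate consumed, right-handed substrate consumed and w·E decomposed, where w, the decomposition constant over the opening left-handed coupling rate, is 0.689 in red and 0.153 in violet.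

Solve the budget at the start, with the substrates at full strength: red gets E of 0.539, and as the left-handed substrate thins faster than the right-handed, its share of the spending falls from there, so this figure, taken on the two substrates charged together, is a ceiling of 26.9 %. Then solve toward the end by one Newton step from below, which reaches the budget exposure 0.635 and a floor of 23.5 %. The time does not bar red from this, because coupling partner held at its solubility for the whole run gives an exposure of 1.65, which is more than the budget needs. Violet's budget exposure of 1.01 is more than the solubility exposure of 0.978, so take the lower figure and a violet ceiling of 31.2 %. I have no floor for violet by hand, but I commit to violet, whose ceiling is higher than red's.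

The forecast begins “Taking equiv and mol% on the total racemate (40 mM): solid 48 mM, catalyst 2.32 mM” and gives red, with 44.8 % for red and 41.5 % for violet, both above my ceilings; we part on that reading of the charge.

The simulation gives violet, with 23.6 % in red, inside my bracket of 23.5 % to 26.9 %, and 29.3 % in violet, below its ceiling. In red, half of the dissolving was done by 3.74 s, the solid reagent stood at 0 % at 12.5 s, and decomposition ran on the dissolved coupling partner to 8.78 mM of decomposed reagent at 25.0 s. In violet, the solid reagent still stood at 30.2 % at 12.5 s, and 2.62 mM of coupling partner remained dissolved at 25.0 s. The neighbour of red with 2.3 mol% of catalyst has w of 1.74 and budget exposure 0.393, which reckons 16.3 %, and it gives 16.2 %.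

The constants are invented; no experiment stands behind them.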